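**Retrosynthetic overview**

- Labels: ring A is the methyl benzoate ring (ester carbon as position 1, diaryl ether carbon at position 2, OMe at position 3, OH at position 5); ring B is the acid ring (B1 CO2H, B2 OH, B3 Cl, B4 CH3, B5 H, B6 ether carbon).
- Feature: B1–B4 carry carboxyl, oxygen, chlorine and methyl on four adjacent carbons, which is the pattern of C3–C6 of a 3-carboxy-4-oxy-5-chloro-6-methyl-2-pyrone; B5–B6 (H, O-aryl) are the two carbons of a ring A aryl ethynyl ether.
- Key disconnection: B6–B1 and B5–B4, made together by inverse-demand [4+2] cycloaddition of the ynol ether to the pyrone and loss of CO2. Ring B is the only ring formed and is formed last, so the crowded ether oxygen is never used in an aryl coupling.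
- Pyrone: di-tert-butyl malonate and diketene, O-MOM, C5 chlorination (3 steps). Ynol ether: 5-iodovanillin by carbonylation, Dakin oxidation, MOM, O-vinylation, bromination/dehydrobromination, second dehydrobromination (6 steps).
- End: one acid treatment removes both MOM groups and the tert-butyl ester; the target has no stereocentre.

Key step: step 10

Remark: diketene is taken as a purchasable, stabilised reagent, and the terminal aryloxyacetylene is assumed to survive a cold neutral work-up long enough to be used as a solution.

**Route**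

Step 1
Reactants: 1 di-tert-butyl malonate; 2 diketene
Product: 5 tert-butyl 4-hydroxy-6-methyl-2-oxo-2H-pyran-3-carboxylate, via acylmalonate 3 (not isolated), via acylketene 4 (not isolated)
Conditions: NaH, THF, 0 °C, then 2; AcOH; PhMe, 90 °C
Reagents that add atoms: none
Why: C-acylation of the sodium malonate by diketene should give tricarbonyl 3, whose doubly activated tert-butyl ester loses tert-butanol on warming (thermal acylketene formation, as known for tert-butyl β-keto esters), and ketene 4 is closed by its enol oxygen to the 4-hydroxy-2-pyrone; both esters being the same, only one pyrone can arise.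

Step 2
Reactants: 5 tert-butyl 4-hydroxy-6-methyl-2-oxo-2H-pyran-3-carboxylate
Product: 6 tert-butyl 4-(methoxymethoxy)-6-methyl-2-oxo-2H-pyran-3-carboxylate
Conditions: MOMCl, iPr2NEt, CH2Cl2, 0 °C to rt
Reagents that add atoms: chloromethyl methyl ether (MOMCl), COCCl
Why: O-alkylation of the acidic 4-hydroxy-2-pyrone with a hard chloromethyl ether (Williamson-type acetal formation) should go to the C4 oxygen, and it masks the enol so that it can neither protonate the ynol ether later nor be halogenated at C3.

Step 3
Reactants: 6 tert-butyl 4-(methoxymethoxy)-6-methyl-2-oxo-2H-pyran-3-carboxylate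
Product: 7 tert-butyl 5-chloro-4-(methoxymethoxy)-6-methyl-2-oxo-2H-pyran-3-carboxylate
Conditions: NCS, DMF, 50 °C, dark
Reagents that add atoms: N-chlorosuccinimide, O=C1CCC(=O)N1Cl
Why: Electrophilic substitution of the 2-pyrone (attack at C5 gives the cation at C6 stabilised by the ring oxygen, then loss of a proton) can only take place at C5 because C3 carries the ester, and the neutral N-chloroimide should spare the MOM acetal and the tert-butyl ester.

Step 4
Reactants: 8 5-iodovanillin
Product: 9 methyl 5-formyl-2-hydroxy-3-methoxybenzoate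
Conditions: PdCl2(PPh3)2 (3 mol %), CO (1 atm), Et3N, MeOH, 65 °C
Reagents that add atoms: carbon monoxide, [C-]#[O+]; methanol, CO
Why: Palladium-catalysed alkoxycarbonylation (oxidative addition of the aryl iodide to zerovalent palladium, CO insertion, methanolysis of the acylpalladium) tolerates the aldehyde and the free ortho phenol.

Step 5
Reactants: 9 methyl 5-formyl-2-hydroxy-3-methoxybenzoate
Product: 11 methyl 2,5-dihydroxy-3-methoxybenzoate, via aryl formate 10 (not isolated)
Conditions: H2O2 (30 % aq.), H2SO4 (cat.), MeOH, rt, argon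
Reagents that add atoms: hydrogen peroxide, OO
Why: Acid-catalysed Dakin oxidation (Baeyer–Villiger-type aryl migration, made possible by the para hydroxyl) should give formate 10, which is methanolysed in the same pot, and methanol as solvent keeps the methyl ester.

Step 6
Reactants: 11 methyl 2,5-dihydroxy-3-methoxybenzoate
Product: 12 methyl 2-hydroxy-3-methoxy-5-(methoxymethoxy)benzoate
Conditions: MOMCl (1.05 equiv), iPr2NEt, CH2Cl2, 0 °C
Reagents that add atoms: chloromethyl methyl ether (MOMCl), COCCl
Why: The C5 hydroxyl is free and unhindered whereas the C2 hydroxyl is hydrogen-bonded to the ester and flanked by the methoxy group, so one equivalent of MOMCl with a weak amine base should give chemoselective mono-protection (acetal formation).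

Step 7
Reactants: 12 methyl 2-hydroxy-3-methoxy-5-(methoxymethoxy)benzoate
Product: 13 methyl 2-(ethenyloxy)-3-methoxy-5-(methoxymethoxy)benzoate
Conditions: (CH2=CHBO)3·pyridine, Cu(OAc)2, pyridine, CH2Cl2, air, rt
Reagents that add atoms: 2,4,6-trivinylcyclotriboroxane–pyridine complex, C=CB1OB(C=C)OB(C=C)O1.c1ccncc1
Why: Copper-promoted oxidative C–O coupling of Chan–Lam type with a vinylboron reagent should vinylate the phenol at room temperature without touching ester or acetal, air returning the copper to its divalent state.

Step 8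
Reactants: 13 methyl 2-(ethenyloxy)-3-methoxy-5-(methoxymethoxy)benzoate
Product: 15 methyl 2-[(2-bromoethenyl)oxy]-3-methoxy-5-(methoxymethoxy)benzoate as an E/Z mixture, via dibromide 14 (not isolated)
Conditions: Br2 (1.0 equiv), CH2Cl2, −78 °C; then DBU, −78 °C to rt
Reagents that add atoms: bromine, BrBr
Why: Electrophilic addition of bromine to the enol ether double bond should be far faster at −78 °C than substitution of the ester-deactivated ring, and DBU then removes HBr from α-bromo ether 14 (base-induced dehydrobromination) to give the 2-bromovinyl ether.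

Step 9
Reactants: 15 methyl 2-[(2-bromoethenyl)oxy]-3-methoxy-5-(methoxymethoxy)benzoate
Product: 16 methyl 2-(ethynyloxy)-3-methoxy-5-(methoxymethoxy)benzoate
Conditions: LiN(iPr)2 (2.2 equiv), THF, −78 °C; pH 7 buffer, cold; used at once as a toluene solution
Reagents that add atoms: none
Why: Base-induced dehydrobromination of a β-halovinyl ether is the classical route to aryloxyacetylenes (anti elimination from the Z isomer, α-deprotonation and 1,2-shift of Fritsch–Buttenberg–Wiechell type from the E isomer), and a lithium amide at −78 °C is chosen because an alkyllithium would add to the methyl ester.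

Step 10
Reactants: 7 tert-butyl 5-chloro-4-(methoxymethoxy)-6-methyl-2-oxo-2H-pyran-3-carboxylate; 16 methyl 2-(ethynyloxy)-3-methoxy-5-(methoxymethoxy)benzoate
Product: 18 tert-butyl 3-chloro-6-[2-methoxy-6-(methoxycarbonyl)-4-(methoxymethoxy)phenoxy]-2-(methoxymethoxy)-4-methylbenzoate, via bridged lactone 17 (not isolated)
Conditions: 16 (2.5 equiv, in portions), PhMe, 2,6-lutidine (0.1 equiv), 110 °C, sealed tube
Reagents that add atoms: none
Why: The terminal, nucleophilic carbon of the aryloxyacetylene bonds to the electrophilic C6 of the pyrone and the oxygen-bearing carbon to C3 in an asynchronous inverse-electron-demand [4+2] cycloaddition, and bridged lactone 17 then loses CO2 by a retro-[4+2] to give the arene directly. The closest known reaction type is the Diels–Alder/CO2-extrusion benzannulation of 3-alkoxycarbonyl-2-pyrones with ketene acetals, ynamines and other electron-rich π partners. Ring B is closed by intermolecular [4+2] annulation, its bonds B6–B1 and B5–B4 forming in one operation from the diene carbons C3–C6 and the two alkyne carbons. No stereocentre remains, since the two bridgeheads of 17 become sp2 carbons when CO2 leaves. The one selectivity needed is regiochemical (aryloxy carbon next to the ester carbon), and it is set by the matched polarisation of the ynol ether (nucleophilic CH) and the pyrone (C6 is the acceptor terminus of the diene conjugated to ester and lactone carbonyls), with sterics in agreement because only the unsubstituted alkyne carbon has to approach the methyl-bearing C6. The 4-alkoxy group slows the diene, so the ynol ether is used in excess and fed in portions, and a trace of hindered base keeps adventitious acid away from the ynol ether and the MOM acetals.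

Step 11
Reactants: 18 tert-butyl 3-chloro-6-[2-methoxy-6-(methoxycarbonyl)-4-(methoxymethoxy)phenoxy]-2-(methoxymethoxy)-4-methylbenzoate
Product: 19 isodihydromaldoxin
Conditions: TFA, CH2Cl2, H2O (5 equiv), 0 °C to rt
Reagents that add atoms: none
Why: Acidolysis with trifluoroacetic acid should cleave the tert-butyl ester by loss of isobutene and hydrolyse both MOM acetals in one operation, while the methyl ester and the diaryl ether are stable to acid.

**Compound list**

1 | di-tert-butyl malonate | CC(C)(C)OC(=O)CC(=O)OC(C)(C)C | starting material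
2 | diketene (4-methylideneoxetan-2-one) | C=C1CC(=O)O1 | starting material
3 | di-tert-butyl 2-(3-oxobutanoyl)propanedioate | CC(=O)CC(=O)C(C(=O)OC(C)(C)C)C(=O)OC(C)(C)C | intermediate
4 | tert-butyl 2-(oxomethylidene)-3,5-dioxohexanoate | CC(=O)CC(=O)C(=C=O)C(=O)OC(C)(C)C | intermediate
5 | tert-butyl 4-hydroxy-6-methyl-2-oxo-2H-pyran-3-carboxylate | CC1=CC(O)=C(C(=O)OC(C)(C)C)C(=O)O1 | intermediate
6 | tert-butyl 4-(methoxymethoxy)-6-methyl-2-oxo-2H-pyran-3-carboxylate | COCOC1=C(C(=O)OC(C)(C)C)C(=O)OC(C)=C1 | intermediate
7 | tert-butyl 5-chloro-4-(methoxymethoxy)-6-methyl-2-oxo-2H-pyran-3-carboxylate | COCOC1=C(C(=O)OC(C)(C)C)C(=O)OC(C)=C1Cl | intermediate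
8 | 5-iodovanillin (4-hydroxy-3-iodo-5-methoxybenzaldehyde) | COc1cc(C=O)cc(I)c1O | starting material
9 | methyl 5-formyl-2-hydroxy-3-methoxybenzoate | COC(=O)c1cc(C=O)cc(OC)c1O | intermediate
10 | methyl 5-(formyloxy)-2-hydroxy-3-methoxybenzoate | COC(=O)c1cc(OC=O)cc(OC)c1O | intermediate
11 | methyl 2,5-dihydroxy-3-methoxybenzoate | COC(=O)c1cc(O)cc(OC)c1O | intermediate
12 | methyl 2-hydroxy-3-methoxy-5-(methoxymethoxy)benzoate | COCOc1cc(OC)c(O)c(c1)C(=O)OC | intermediate
13 | methyl 2-(ethenyloxy)-3-methoxy-5-(methoxymethoxy)benzoate | COCOc1cc(OC)c(OC=C)c(c1)C(=O)OC | intermediate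
14 | methyl 2-(1,2-dibromoethoxy)-3-methoxy-5-(methoxymethoxy)benzoate (racemic) | COCOc1cc(OC)c(OC(Br)CBr)c(c1)C(=O)OC | intermediate
15 | methyl 2-[(2-bromoethenyl)oxy]-3-methoxy-5-(methoxymethoxy)benzoate (E/Z mixture) | COCOc1cc(OC)c(OC=CBr)c(c1)C(=O)OC | intermediate
16 | methyl 2-(ethynyloxy)-3-methoxy-5-(methoxymethoxy)benzoate | COCOc1cc(OC)c(OC#C)c(c1)C(=O)OC | intermediate
17 | tert-butyl 7-chloro-5-[2-methoxy-6-(methoxycarbonyl)-4-(methoxymethoxy)phenoxy]-8-(methoxymethoxy)-1-methyl-3-oxo-2-oxabicyclo[2.2.2]octa-5,7-diene-4-carboxylate (racemic; the two bridgeheads are tied to each other by the bicycle) | CC(C)(C)OC(=O)C12C(=O)OC(C)(C(Cl)=C1OCOC)C=C2Oc3c(OC)cc(OCOC)cc3C(=O)OC | intermediate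
18 | tert-butyl 3-chloro-6-[2-methoxy-6-(methoxycarbonyl)-4-(methoxymethoxy)phenoxy]-2-(methoxymethoxy)-4-methylbenzoate | COCOc1cc(OC)c(Oc2cc(C)c(Cl)c(OCOC)c2C(=O)OC(C)(C)C)c(c1)C(=O)OC | intermediate
19 | isodihydromaldoxin, 3-chloro-2-hydroxy-6-[4-hydroxy-2-methoxy-6-(methoxycarbonyl)phenoxy]-4-methylbenzoic acid | COC(=O)c1cc(O)cc(OC)c1Oc1cc(C)c(Cl)c(O)c1C(=O)O | target

**Step count**

Total: 11 steps. Longest linear sequence: 8 steps (steps 4 to 11, from 5-iodovanillin).

**Steps most likely to fail**

Step 10. The 4-alkoxy group raises the LUMO of the pyrone and the methyl group shields C6, so the cycloaddition may be slower than thermal oligomerisation of the terminal aryloxyacetylene. The fallback sets out from phenol 12 and comes back at 18, making the ether bond by a copper-catalysed Ullmann coupling with a ring B bromide built from purchased 2-chloro-3-methylphenol. MOMCl and iPr2NEt should give 2-chloro-1-(methoxymethoxy)-3-methylbenzene F1. Iridium-catalysed C–H borylation ([Ir(OMe)(cod)]2, 4,4'-di-tert-butyl-2,2'-bipyridine, B2pin2) should go to the only ring position without an ortho neighbour and give 2-[4-chloro-3-(methoxymethoxy)-5-methylphenyl]-4,4,5,5-tetramethyl-1,3,2-dioxaborolane F2. CuBr2 in aqueous methanol should exchange boron for bromine to give 5-bromo-2-chloro-1-(methoxymethoxy)-3-methylbenzene F3. LiN(iPr)2 at −78 °C should remove the proton between bromine and the MOM ether to give [6-bromo-3-chloro-2-(methoxymethoxy)-4-methylphenyl]lithium F4, which Boc2O traps as tert-butyl 6-bromo-3-chloro-2-(methoxymethoxy)-4-methylbenzoate F5. F5 and phenol 12 are then joined with CuI, picolinic acid and K3PO4 in DMSO at 90 °C to give 18.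

Step 3. C5 of the ester-bearing pyrone is a weak nucleophile, so chlorination may stall, or be overtaken by loss of the MOM group or attack at the 6-methyl group. The fallback sets out from malonate 1 and comes back at 7, bringing the chlorine in with the acetylketene unit instead of by substitution on the ring. Purchased 2,2,6-trimethyl-4H-1,3-dioxin-4-one is chlorinated at C5 with NCS in acetic acid to 5-chloro-2,2,6-trimethyl-4H-1,3-dioxin-4-one F6. Heated at 110 °C in toluene with the sodium enolate of 1 (NaH), F6 should lose acetone to give 2-chloro-3-oxobut-1-en-1-one F7, which acylates the enolate at carbon to di-tert-butyl 2-(2-chloro-3-oxobutanoyl)propanedioate F8. After acidification this should close as in step 1, through tert-butyl 4-chloro-2-(oxomethylidene)-3,5-dioxohexanoate F9, to tert-butyl 5-chloro-4-hydroxy-6-methyl-2-oxo-2H-pyran-3-carboxylate F10. MOMCl and iPr2NEt then give 7.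

Step 7. The phenol is flanked on both sides, hydrogen-bonded to the ester and able to chelate copper, so C–O bond formation may be slow while the vinylboron reagent is consumed by protodeboronation and homocoupling. The fallback sets out from phenol 12 and comes back at 13, replacing the oxidative coupling by alkylation and elimination. Alkylation of 12 with 1,2-dibromoethane (K2CO3, DMF) should give methyl 2-(2-bromoethoxy)-3-methoxy-5-(methoxymethoxy)benzoate F11. PhSeNa (from PhSeSePh and NaBH4 in ethanol) should displace bromide to give methyl 3-methoxy-5-(methoxymethoxy)-2-[2-(phenylselanyl)ethoxy]benzoate F12. NaIO4 should oxidise it to methyl 3-methoxy-5-(methoxymethoxy)-2-[2-(phenylseleninyl)ethoxy]benzoate F13, which on warming undergoes selenoxide syn elimination to 13.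

**Further compounds**

F1 | step 10 | 2-chloro-1-(methoxymethoxy)-3-methylbenzene | COCOc1cccc(C)c1Cl
F2 | step 10 | 2-[4-chloro-3-(methoxymethoxy)-5-methylphenyl]-4,4,5,5-tetramethyl-1,3,2-dioxaborolane | COCOc1cc(cc(C)c1Cl)B1OC(C)(C)C(C)(C)O1
F3 | step 10 | 5-bromo-2-chloro-1-(methoxymethoxy)-3-methylbenzene | COCOc1cc(Br)cc(C)c1Cl
F4 | step 10 | [6-bromo-3-chloro-2-(methoxymethoxy)-4-methylphenyl]lithium | [Li]c1c(Br)cc(C)c(Cl)c1OCOC
F5 | step 10 | tert-butyl 6-bromo-3-chloro-2-(methoxymethoxy)-4-methylbenzoate | COCOc1c(Cl)c(C)cc(Br)c1C(=O)OC(C)(C)C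
F6 | step 3 | 5-chloro-2,2,6-trimethyl-4H-1,3-dioxin-4-one | CC1=C(Cl)C(=O)OC(C)(C)O1
F7 | step 3 | 2-chloro-3-oxobut-1-en-1-one | CC(=O)C(Cl)=C=O
F8 | step 3 | di-tert-butyl 2-(2-chloro-3-oxobutanoyl)propanedioate (racemic, enolisable) | CC(=O)C(Cl)C(=O)C(C(=O)OC(C)(C)C)C(=O)OC(C)(C)C
F9 | step 3 | tert-butyl 4-chloro-2-(oxomethylidene)-3,5-dioxohexanoate | CC(=O)C(Cl)C(=O)C(=C=O)C(=O)OC(C)(C)C
F10 | step 3 | tert-butyl 5-chloro-4-hydroxy-6-methyl-2-oxo-2H-pyran-3-carboxylate | CC1=C(Cl)C(O)=C(C(=O)OC(C)(C)C)C(=O)O1
F11 | step 7 | methyl 2-(2-bromoethoxy)-3-methoxy-5-(methoxymethoxy)benzoate | COCOc1cc(OC)c(OCCBr)c(c1)C(=O)OC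
F12 | step 7 | methyl 3-methoxy-5-(methoxymethoxy)-2-[2-(phenylselanyl)ethoxy]benzoate | COCOc1cc(OC)c(OCC[Se]c2ccccc2)c(c1)C(=O)OC
F13 | step 7 | methyl 3-methoxy-5-(methoxymethoxy)-2-[2-(phenylseleninyl)ethoxy]benzoate | COCOc1cc(OC)c(OCC[Se](=O)c2ccccc2)c(c1)C(=O)OC
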